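The spring run, charged with 12 mM of starting material at 20 °C, climbed steadily to 83.3% at 8.00 h. The noon run, with 18 mM at 25 °C and the same 9 µM of free enzyme, reads flat from 6.00 h to 96.0 h, and its readings average 23.0%, each with a scatter of 0.5 percentage points.

| flask | starting material | protic impurity | free enzyme | temperature | remark | time |
|---|---|---|---|---|---|---|
| noon | 18 mM | 0.90 mM | 9 µM | 25 °C | the very flask that is asked about, followed so far |  |
| spring | 12 mM | 0.90 mM | 9 µM | 20 °C | run made earlier |  |
| flask | 18 mM | 0.900 mM | 9.0 µM | 25 °C |  | 5.0 d |

| run | time / h | product / % |
|---|---|---|
| noon | 6.00 | 23.0 |
| noon | 20.0 | 22.5 |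
| noon | 30.0 | 22.9 |
| noon | 48.0 | 22.8 |
| noon | 72.0 | 23.5 |
| noon | 96.0 | 23.3 |
| spring | 1.33 | 31.4 |
| spring | 3.00 | 51.8 |
| spring | 4.00 | 61.9 |
| spring | 6.00 | 74.5 |
| spring | 8.00 | 83.3 |

(readings scatter by 0.5 percentage points)

- eta: at 5.0 d add free enzyme, 100% of the amount charged, then wait 2.5 d
- gamma: at 5.0 d take out 90% of the product then present, then wait 2.5 d
- beta: at 5.0 d raise the temperature by 10 K, then wait 2.5 d
- theta: change nothing and wait 2.5 d more

- product that was removed still counts
- additions bring no volume worth counting

1. product, in percent of the starting material first charged, at 5.0 d
2. what to do for the largest gain in product; "none" if nothing gains more than 2 percentage points (eta / gamma / beta / theta / none)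
3. product present, with what was taken out counted in, in percent of the starting material first charged, after gamma
4. product present, with what was taken out counted in, in percent of the starting material first charged, after beta

A catalyst returns after each round, so product can grow while working enzyme and starting material both stand in a flask. The spring run made 10.0 mM of product, more than the 4.14 mM of the noon run, so product at the noon level did not stop the spring run. The flat noon curve therefore reads as enzyme that stopped working, and the useful number is a count, not a rate. Divided by the enzyme charged, the noon plateau gives 460 molecules of product per enzyme. Call this the turnover capacity, the field's turnover number. It is a reading at the noon conditions: the spring run, with another charge and temperature, is past 1110 and was still rising at its last reading. So it is carried here at 18 mM and 25 °C.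

For the asked flask, which is the noon run followed on, the capacity puts product at 23.0% at 5.0 d. Taking out product or heating by 10 K adds no working enzyme, so gamma and beta stay at that plateau, and so does waiting. Eta adds 100% of the enzyme charged, which is a second count worth about 23 points, beyond the margin of 2 points.

The forecast gives 23% now, 23% after gamma, 23.2% after beta and eta as best, with a gain of 15 to 20 points, on the ground that “dead enzyme stays dead”. The flask gives 22.9% at 5.0 d, 22.9% after gamma and 22.9% after beta, and eta gains 40 points.

    free enzyme → unfolded enzyme (k = 2.30 × 10⁻⁷ s⁻¹, Ea = 252 kJ mol⁻¹)
    starting material + free enzyme → product + free enzyme, rate k2*[starting material]*[free enzyme]/(1 + ([starting material]/Km2) + ([starting material]/Ksi2)^2) (0.570 mM, 5.60 mM, k = 340 L mol⁻¹ s⁻¹, Ea = 41.0 kJ mol⁻¹)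
    starting material + protic impurity → quenched substrate (k = 0.0480 L mol⁻¹ s⁻¹, Ea = 63.0 kJ mol⁻¹)
    starting material + free enzyme → spent catalyst (k = 0.0210 L mol⁻¹ s⁻¹, Ea = 57.0 kJ mol⁻¹)
    (constants at 25 °C)

At 120 h spent catalyst holds 99.9% of this flask's enzyme, so its capacity is the product step over the step to spent catalyst. That ratio is 377 at the charge and 556 at the 72.0% left, with the reading between them. Eta's enzyme starts from the upper figure, and its gain stands above the reckoned 23 points. The main reason for the low product at 5.0 d is the plain denominator term in starting material of the product step: without it this flask reaches 95.9%, not 22.9%. For the neighbour charged with 0.0022 mM of free enzyme, the capacity gives 5.62%; the computed result is 4.97%.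

The data were generated by integration for an exercise; scatter was added.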